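**Plan**

- Retrosynthesis (cladiellane numbering, see remark): C6–OMe/C7–OH go back to a C6=C7 olefin, C11 OAc/Me to a C11 ketone, and the lactone (O3–C16, C15–C16) to a 14-acetyl group. C1–C10 and C13–C14 are then cut together ([4+2]), followed by C1=C14 (Wittig), C11–C12 (vinyl Grignard), C6=C7 (RCM), C3–C4 (Grignard), C2–C3 (aldol), O–C2 (Williamson) and C8–C9 (methallylation).
- Forward ring order: oxonene (ring A, RCM), then tetrahydrofuran (ring B) and cyclohexene (ring C) in one intramolecular Diels–Alder step, then the seven-membered lactone (ring D), the C11 acetate and the C6/C7 oxygenation.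
- Enabling feature: the ether oxygen of the oxonane links C2 and C9, so it is a ready three-atom tether between C1 and C10. The cyclohexane C1–C10–C11–C12–C13–C14, oxygenated at C11 and carbon-branched at C14, is the retron of a 2-siloxydiene (C10–C13) plus enone (C1=C14) cycloaddition.
- Stereochemistry: C9 by Brown methallylation; C2 by Evans aldol; C3 by chelate-controlled Grignard addition; C1, C10, C14 by the cycloaddition under control of the oxonene; C11 by axial methyl addition; C15 by hydroboration; C7 by peripheral osmylation; C6 by oxidation then hydroxyl-directed reduction.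

Key step: step 16

Remark: cladiellane numbering is used (C1/C10 ring-fusion carbons, C2/C9 ether carbons, C3 the methyl-bearing lactone carbinol, C6 OMe, C7 Me/OH, C11 Me/OAc, C14 bears C15, C16 the lactone carbonyl); the target is (1S,2S,3S,6R,7R,9S,10R,11R,14R,15R). Aldehyde 1 is taken as a catalogue compound.

**Step 1**
Reactants: 1 3-[(4-methoxybenzyl)oxy]propanal
Product: 2 (3S)-1-[(4-methoxybenzyl)oxy]-5-methylhex-5-en-3-ol
Conditions: (−)-Ipc2BOMe, CH2=C(CH3)CH2MgCl, Et2O, −78 °C → rt; then 1, −78 °C; NaOH, H2O2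
Reagents that add atoms: 2-methylallylmagnesium chloride, CC(=C)C[Mg]Cl
Why: Brown asymmetric methallylboration through a chair six-membered transition state, in which the isopinocampheyl groups (from (+)-α-pinene) select the aldehyde face that gives the (S)-carbinol, the future C9.

**Step 2**
Reactants: 2 homoallylic alcohol
Product: 3 alkoxyacetic acid
Conditions: NaH, BrCH2CO2H, THF/DMF, 0 °C → rt
Reagents that add atoms: bromoacetic acid, OC(=O)CBr
Why: Williamson ether synthesis, the sodium alkoxide displacing bromide from sodium bromoacetate without touching the stereocentre.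

**Step 3**
Reactants: 3 alkoxyacetic acid
Product: 5 glycolyl imide, via mixed pivalic anhydride 4 (not isolated)
Conditions: t-BuCOCl, Et3N, THF, −78 → 0 °C; then (R)-4-benzyl-2-oxazolidinone, n-BuLi, THF, −78 °C → rt
Reagents that add atoms: (R)-4-benzyl-2-oxazolidinone, O=C1OC[C@@H](Cc2ccccc2)N1
Why: N-acylation of the lithiated oxazolidinone by the mixed anhydride at its unhindered glycolyl carbonyl.

**Step 4**
Reactants: 5 glycolyl imide
Product: 7 syn-aldol adduct, via boron enolate 6 (not isolated)
Conditions: Bu2BOTf, i-Pr2NEt, CH2Cl2, −78 → 0 °C; CH3CHO, −78 → 0 °C; pH 7 buffer, MeOH, H2O2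
Reagents that add atoms: acetaldehyde, CC=O
Why: Evans syn-aldol reaction, the (Z)-boron enolate adding through a Zimmerman–Traxler chair on the face opposite the benzyl group, which sets C2 (the adjacent carbinol centre is oxidised away in step 7).

**Step 5**
Reactants: 7 syn-aldol adduct
Product: 8 1,3-diol
Conditions: LiBH4, MeOH, THF, 0 °C
Reagents that add atoms: none
Why: Borohydride reductive cleavage of the N-acyl oxazolidinone to the primary alcohol, with release of the auxiliary.

**Step 6**
Reactants: 8 1,3-diol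
Product: 9 primary pivalate
Conditions: t-BuCOCl, pyridine, CH2Cl2, 0 °C
Reagents that add atoms: pivaloyl chloride, CC(C)(C)C(Cl)=O
Why: Selective acylation of the primary over the secondary hydroxyl by the bulky acid chloride.

**Step 7**
Reactants: 9 primary pivalate
Product: 10 α-alkoxy methyl ketone
Conditions: Dess–Martin periodinane, NaHCO3, CH2Cl2, 0 °C → rt
Reagents that add atoms: none
Why: Dess–Martin oxidation of the secondary alcohol under buffered conditions that should not epimerise C2.

**Step 8**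
Reactants: 10 α-alkoxy methyl ketone
Product: 11 tertiary alcohol (RCM diene)
Conditions: CH2=CHCH2CH2MgBr, MgBr2·OEt2, CH2Cl2/Et2O, −78 °C
Reagents that add atoms: but-3-enylmagnesium bromide, C=CCC[Mg]Br
Why: Cram-chelate-controlled Grignard addition, magnesium bridging the ketone and the α-ether oxygen so that the nucleophile enters from the side of the C2 hydrogen and sets the C3 carbinol syn to the C2 oxygen.

**Step 9**
Reactants: 11 tertiary alcohol (RCM diene)
Product: 12 (Z)-oxonene
Conditions: second-generation Grubbs catalyst (H2IMes)(PCy3)Cl2Ru=CHPh (10 mol %), CH2Cl2 (2 mM), 40 °C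
Reagents that add atoms: none
Why: Ring-closing metathesis, favoured by the gauche preference about the two C–O bonds of the doubly α-branched ether, with the nine-membered ring able to hold only the (Z)-trisubstituted olefin.

**Step 10**
Reactants: 12 (Z)-oxonene
Product: 13 primary alcohol
Conditions: DDQ, CH2Cl2/pH 7 buffer, 0 °C
Reagents that add atoms: none
Why: Oxidative cleavage of the p-methoxybenzyl ether by DDQ, which should leave the pivalate, the tertiary alcohol and the isolated olefin untouched.

**Step 11**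
Reactants: 13 primary alcohol
Product: 14 β-alkoxy aldehyde
Conditions: Dess–Martin periodinane, NaHCO3, CH2Cl2, 0 °C
Reagents that add atoms: none
Why: Dess–Martin oxidation under neutral buffered conditions that avoid β-elimination of the ether oxygen.

**Step 12**
Reactants: 14 β-alkoxy aldehyde
Product: 15 allylic alcohol (both carbinol epimers)
Conditions: CH2=CHMgBr (3 equiv), THF, −78 °C
Reagents that add atoms: vinylmagnesium bromide, C=C[Mg]Br
Why: Grignard 1,2-addition to the aldehyde, far faster at −78 °C than attack on the pivalate; the uncontrolled carbinol centre is removed in step 13.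

**Step 13**
Reactants: 15 allylic alcohol
Product: 16 vinyl ketone
Conditions: Dess–Martin periodinane, NaHCO3, CH2Cl2, 0 °C
Reagents that add atoms: none
Why: Dess–Martin oxidation of the allylic alcohol to the enone.

**Step 14**
Reactants: 16 vinyl ketone
Product: 17 (Z)-2-siloxydiene, 3-O-triethylsilyl ether
Conditions: Et3SiOTf (2.5 equiv), Et3N, CH2Cl2, −78 → 0 °C
Reagents that add atoms: triethylsilyl trifluoromethanesulfonate, CC[Si](CC)(CC)OS(=O)(=O)C(F)(F)F
Why: Soft enolisation at the only enolisable position (C10) gives the (Z)-silyl dienol ether without a free enolate that could expel the β-ether oxygen, and the tertiary alcohol is silylated in the same operation.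

**Step 15**
Reactants: 17 siloxydiene pivalate
Product: 18 primary alcohol
Conditions: i-Bu2AlH, CH2Cl2, −78 °C; aq. potassium sodium tartrate
Reagents that add atoms: none
Why: Reductive cleavage of the pivalate by the aluminium hydride under non-acidic conditions that should spare both silyl ethers.

**Step 16**
Reactants: 18 primary alcohol
Product: 21 tricyclic Diels–Alder adduct (14-acetyl; C11=C12 triethylsilyl enol ether; 3-OTES), via aldehyde 19 (not isolated), via tetraene enone 20 (not isolated)
Conditions: SO3·pyridine, DMSO, i-Pr2NEt, CH2Cl2, 0 °C; then Ph3P=CHC(O)CH3, rt; then toluene, 60 °C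
Reagents that add atoms: 1-(triphenylphosphoranylidene)propan-2-one, CC(=O)C=P(c1ccccc1)(c1ccccc1)c1ccccc1
Why: Parikh–Doering oxidation gives the α-alkoxy aldehyde 19, the stabilised ylide converts it (Wittig olefination) into the (E)-enone 20, and this tetraene undergoes a normal-electron-demand intramolecular Diels–Alder reaction in which the 2-siloxydiene C10=C11–C12=C13 and the enone C1=C14 combine suprafacially to form C1–C10 and C13–C14 in one concerted step. The closest known reaction type is the exo-selective intramolecular Diels–Alder reaction of cyclic ethers that carry diene and dienophile on the two α-carbons, which gives cis-fused hydroisobenzofurans. Two rings close together: the cyclohexene by the [4+2] cycloaddition itself and the tetrahydrofuran through the C1–C10 bond, exo with respect to both reacting π-bonds (type 1 cycloaddition with the three-atom tether C2–O–C9). All three new stereocentres are substrate-controlled: the nine-membered ring holds the side chains cis across the ether oxygen and lets them meet only on the face turned away from ring carbons C3 and C8, placing H1 and H10 anti to H2 and H9; the tether is endo and the acetyl group exo, so H1 and H10 are cis; and the (E)-enone geometry is copied into the trans relationship of the C14 acetyl group to C2. The step needs exo over endo selectivity, one diene face, and cycloaddition in preference to hydrolysis of the dienol ether or intermolecular reaction; the ring constraint, the matched siloxydiene/enone electronics, amine-buffered conditions and high dilution should secure these.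

**Step 17**
Reactants: 21 Diels–Alder adduct
Product: 22 14-isopropenyl compound
Conditions: Ph3PCH3Br, KOt-Bu, THF, 0 °C → rt
Reagents that add atoms: methyltriphenylphosphonium bromide, C[P+](c1ccccc1)(c1ccccc1)c1ccccc1.[Br-]
Why: Wittig methylenation of the methyl ketone; the equatorial C14 side chain trans to C2 is the thermodynamically preferred arrangement, so the basic ylide should not erode it.

**Step 18**
Reactants: 22 14-isopropenyl compound
Product: 23 C11 ketone with free C3 hydroxyl
Conditions: HF·pyridine, pyridine, THF, 0 °C → rt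
Reagents that add atoms: none
Why: Fluoride desilylation cleaves the silyl enol ether (to the ketone) and the tertiary silyl ether under buffered conditions that should not enolise C10.

**Step 19**
Reactants: 23 C11 ketone
Product: 24 C3,C11-diol (C11 methyl cis to H10)
Conditions: CH3MgBr (4 equiv), THF, −78 → 0 °C
Reagents that add atoms: methylmagnesium bromide, C[Mg]Br
Why: Grignard addition to the cyclohexanone, methyl entering axially on the convex face anti to the axial C10–C9 bond (Felkin–Anh/torsional control), which puts the C11 oxygen equatorial and cis to C9.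

**Step 20**
Reactants: 24 C3,C11-diol
Product: 26 triol (C16 primary alcohol), via alkylborane 25 (not isolated)
Conditions: 9-BBN, THF, 0 °C → rt; then NaOH, H2O2, 0 °C
Reagents that add atoms: hydrogen peroxide, OO
Why: Hydroboration–oxidation, chemoselective for the 1,1-disubstituted over the trisubstituted olefin; with H14 eclipsing the double bond (allylic strain) the bulky borane attacks anti to C1, from the C13 side, which sets C15.

**Step 21**
Reactants: 26 triol
Product: 29 lactone with free C11 hydroxyl, via hydroxy aldehyde 27 (not isolated), via lactol 28 (not isolated)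
Conditions: TEMPO (20 mol %), PhI(OAc)2 (3 equiv), CH2Cl2, rt
Reagents that add atoms: none
Why: Oxoammonium (TEMPO) oxidation of the primary alcohol to the aldehyde, which the proximate C3 hydroxyl traps as a seven-membered lactol that is oxidised on to the lactone (oxidative lactonisation of a diol); the tertiary alcohols and the olefin are inert.

**Step 22**
Reactants: 29 lactone
Product: 30 C11 acetate
Conditions: Ac2O, DMAP, Et3N, CH2Cl2, 40 °C
Reagents that add atoms: acetic anhydride, CC(=O)OC(C)=O
Why: DMAP-catalysed (Steglich-type) acetylation of the only remaining hydroxyl, the equatorial tertiary C11 alcohol.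

**Step 23**
Reactants: 30 C11 acetate
Product: 31 (6S,7R)-cis-diol
Conditions: OsO4 (5 mol %), NMO, acetone/H2O, rt
Reagents that add atoms: N-methylmorpholine N-oxide, C[N+]1([O-])CCOCC1; water, O
Why: Upjohn syn-dihydroxylation of the only olefin on its exposed peripheral face (the face away from the inward-pointing C3 oxygen), which sets C7 as in the target and C6 opposite to it.

**Step 24**
Reactants: 31 cis-diol
Product: 32 6-keto-7-hydroxy compound
Conditions: SO3·pyridine, DMSO, i-Pr2NEt, CH2Cl2, 0 °C → rt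
Reagents that add atoms: none
Why: Parikh–Doering oxidation of the secondary alcohol; the tertiary alcohol cannot react and the diol is not cleaved.

**Step 25**
Reactants: 32 α-hydroxy ketone
Product: 33 (6R,7R)-trans-diol
Conditions: Me4NBH(OAc)3, AcOH/MeCN, −30 → 0 °C
Reagents that add atoms: none
Why: Hydroxyl-directed reduction, the C7 alkoxyborohydride delivering hydride to C6 on the peripheral face on which the C7 oxygen sits (the other face is screened by the C7 methyl and the ring), so the new C6 hydroxyl is trans to the C7 hydroxyl.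

**Step 26**
Reactants: 33 trans-diol
Product: 34 target
Conditions: MeOTf, 2,6-di-tert-butyl-4-methylpyridine, CH2Cl2, 0 °C → rt
Reagents that add atoms: methyl trifluoromethanesulfonate, COS(=O)(=O)C(F)(F)F
Why: O-Methylation of the secondary hydroxyl by a small, powerful electrophile under non-basic conditions, the tertiary hydroxyl being too hindered to compete and the lactone and acetate not being exposed to base.

**Compound list**

1 | 3-[(4-methoxybenzyl)oxy]propanal | COc1ccc(COCCC=O)cc1 | starting material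
2 | (3S)-1-[(4-methoxybenzyl)oxy]-5-methylhex-5-en-3-ol | O[C@H](CCOCc1ccc(OC)cc1)CC(C)=C | intermediate
3 | 2-({(3S)-1-[(4-methoxybenzyl)oxy]-5-methylhex-5-en-3-yl}oxy)acetic acid | OC(=O)CO[C@H](CCOCc1ccc(OC)cc1)CC(C)=C | intermediate
4 | mixed anhydride of 3 with pivalic acid | CC(C)(C)C(=O)OC(=O)CO[C@H](CCOCc1ccc(OC)cc1)CC(C)=C | intermediate
5 | (4R)-4-benzyl-3-[2-({(3S)-1-[(4-methoxybenzyl)oxy]-5-methylhex-5-en-3-yl}oxy)acetyl]oxazolidin-2-one | O=C1OC[C@@H](Cc2ccccc2)N1C(=O)CO[C@H](CCOCc3ccc(OC)cc3)CC(C)=C | intermediate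
6 | dibutylboron (Z)-enolate of 5 | CCCCB(CCCC)O/C(N1C(=O)OC[C@H]1Cc1ccccc1)=C\O[C@H](CCOCc1ccc(OC)cc1)CC(C)=C | intermediate
7 | (4R)-4-benzyl-3-[(2R,3S)-3-hydroxy-2-({(3S)-1-[(4-methoxybenzyl)oxy]-5-methylhex-5-en-3-yl}oxy)butanoyl]oxazolidin-2-one | O=C1OC[C@@H](Cc2ccccc2)N1C(=O)[C@@H]([C@H](C)O)O[C@H](CCOCc3ccc(OC)cc3)CC(C)=C | intermediate
8 | (2S,3S)-2-({(3S)-1-[(4-methoxybenzyl)oxy]-5-methylhex-5-en-3-yl}oxy)butane-1,3-diol | OC[C@@H]([C@H](C)O)O[C@H](CCOCc1ccc(OC)cc1)CC(C)=C | intermediate
9 | (2S,3S)-3-hydroxy-2-({(3S)-1-[(4-methoxybenzyl)oxy]-5-methylhex-5-en-3-yl}oxy)butyl pivalate | CC(C)(C)C(=O)OC[C@@H]([C@H](C)O)O[C@H](CCOCc1ccc(OC)cc1)CC(C)=C | intermediate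
10 | (2S)-2-({(3S)-1-[(4-methoxybenzyl)oxy]-5-methylhex-5-en-3-yl}oxy)-3-oxobutyl pivalate | CC(C)(C)C(=O)OC[C@@H](C(C)=O)O[C@H](CCOCc1ccc(OC)cc1)CC(C)=C | intermediate
11 | (2S,3S)-3-hydroxy-3-methyl-2-({(3S)-1-[(4-methoxybenzyl)oxy]-5-methylhex-5-en-3-yl}oxy)hept-6-en-1-yl pivalate | CC(C)(C)C(=O)OC[C@@H]([C@@](C)(O)CCC=C)O[C@H](CCOCc1ccc(OC)cc1)CC(C)=C | intermediate
12 | [(2S,3S,6Z,9S)-3-hydroxy-9-{2-[(4-methoxybenzyl)oxy]ethyl}-3,7-dimethyl-2,3,4,5,8,9-hexahydrooxonin-2-yl]methyl pivalate | CC(C)(C)C(=O)OC[C@@H]1O[C@H](CCOCc2ccc(OC)cc2)C/C(C)=C\CC[C@]1(C)O | intermediate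
13 | [(2S,3S,6Z,9S)-3-hydroxy-9-(2-hydroxyethyl)-3,7-dimethyl-2,3,4,5,8,9-hexahydrooxonin-2-yl]methyl pivalate | CC(C)(C)C(=O)OC[C@@H]1O[C@H](CCO)C/C(C)=C\CC[C@]1(C)O | intermediate
14 | [(2S,3S,6Z,9S)-3-hydroxy-3,7-dimethyl-9-(2-oxoethyl)-2,3,4,5,8,9-hexahydrooxonin-2-yl]methyl pivalate | CC(C)(C)C(=O)OC[C@@H]1O[C@H](CC=O)C/C(C)=C\CC[C@]1(C)O | intermediate
15 | [(2S,3S,6Z,9S)-3-hydroxy-9-(2-hydroxybut-3-en-1-yl)-3,7-dimethyl-2,3,4,5,8,9-hexahydrooxonin-2-yl]methyl pivalate, both side-chain carbinol epimers | CC(C)(C)C(=O)OC[C@@H]1O[C@H](CC(O)C=C)C/C(C)=C\CC[C@]1(C)O | intermediate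
16 | [(2S,3S,6Z,9S)-3-hydroxy-3,7-dimethyl-9-(2-oxobut-3-en-1-yl)-2,3,4,5,8,9-hexahydrooxonin-2-yl]methyl pivalate | CC(C)(C)C(=O)OC[C@@H]1O[C@H](CC(=O)C=C)C/C(C)=C\CC[C@]1(C)O | intermediate
17 | [(2S,3S,6Z,9S)-3,7-dimethyl-3-(triethylsilyloxy)-9-[(1Z)-2-(triethylsilyloxy)buta-1,3-dien-1-yl]-2,3,4,5,8,9-hexahydrooxonin-2-yl]methyl pivalate | CC(C)(C)C(=O)OC[C@@H]1O[C@H](/C=C(O[Si](CC)(CC)CC)/C=C)C/C(C)=C\CC[C@]1(C)O[Si](CC)(CC)CC | intermediate
18 | primary alcohol from 17: [(2S,3S,6Z,9S)-3,7-dimethyl-3-(triethylsilyloxy)-9-[(1Z)-2-(triethylsilyloxy)buta-1,3-dien-1-yl]-2,3,4,5,8,9-hexahydrooxonin-2-yl]methanol | OC[C@@H]1O[C@H](/C=C(O[Si](CC)(CC)CC)/C=C)C/C(C)=C\CC[C@]1(C)O[Si](CC)(CC)CC | intermediate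
19 | oxonin-2-carbaldehyde from 18 (same spatial arrangement at C2, C3, C9) | O=C[C@@H]1O[C@H](/C=C(O[Si](CC)(CC)CC)/C=C)C/C(C)=C\CC[C@]1(C)O[Si](CC)(CC)CC | intermediate
20 | (3E)-4-(oxonin-2-yl)but-3-en-2-one from 19: (E)-enone on C2, (Z)-siloxydiene on C9 | CC(=O)/C=C/[C@@H]1O[C@H](/C=C(O[Si](CC)(CC)CC)/C=C)C/C(C)=C\CC[C@]1(C)O[Si](CC)(CC)CC | intermediate
21 | tricyclic adduct: (6Z)-oxonene bridged by the 2,9-ether to a cis-fused tetrahydrofuran/cyclohexene; C11=C12 triethylsilyl enol ether, 3-OTES, 14-acetyl trans to C2, H1/H10 cis and anti to H2/H9; C1, C2, C3, C9, C10, C14 arranged as in the target | CC(=O)[C@@H]1CC=C(O[Si](CC)(CC)CC)[C@@H]2[C@H]1[C@@H]3O[C@H]2C/C(C)=C\CC[C@]3(C)O[Si](CC)(CC)CC | intermediate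
22 | 14-isopropenyl analogue of 21 | CC(=C)[C@@H]1CC=C(O[Si](CC)(CC)CC)[C@@H]2[C@H]1[C@@H]3O[C@H]2C/C(C)=C\CC[C@]3(C)O[Si](CC)(CC)CC | intermediate
23 | 14-isopropenyl C11 ketone with free C3 tertiary alcohol, (6Z)-olefin, stereocentres as in the target | CC(=C)[C@@H]1CCC(=O)[C@@H]2[C@H]1[C@@H]3O[C@H]2C/C(C)=C\CC[C@]3(C)O | intermediate
24 | C3,C11-diol: 11-methyl cis to H10, 11-hydroxyl cis to C9, 14-isopropenyl | CC(=C)[C@@H]1CC[C@@](C)(O)[C@@H]2[C@H]1[C@@H]3O[C@H]2C/C(C)=C\CC[C@]3(C)O | intermediate
25 | B-alkyl-9-borabicyclo[3.3.1]nonane adduct of 24 (boron on C16, C15 as in the target) | C[C@@H](CB1C2CCCC1CCC2)[C@@H]1CC[C@@](C)(O)[C@@H]2[C@H]1[C@@H]3O[C@H]2C/C(C)=C\CC[C@]3(C)O | intermediate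
26 | triol: C16 primary alcohol (C15 as in the target), C3 and C11 tertiary alcohols, (6Z)-olefin | OC[C@H](C)[C@@H]1CC[C@@](C)(O)[C@@H]2[C@H]1[C@@H]3O[C@H]2C/C(C)=C\CC[C@]3(C)O | intermediate
27 | C16 aldehyde of 26 | O=C[C@H](C)[C@@H]1CC[C@@](C)(O)[C@@H]2[C@H]1[C@@H]3O[C@H]2C/C(C)=C\CC[C@]3(C)O | intermediate
28 | seven-membered lactol (C16 hemiacetal with O3) | C/C1=C/CC[C@]2(C)OC(O)[C@H](C)[C@@H]3CC[C@@](C)(O)[C@@H]4[C@H]3[C@@H]2O[C@H]4C1 | intermediate
29 | (1S,2S,3S,6Z,9S,10R,11R,14R,15R)-tetracyclic lactone with free C11 hydroxyl and C6=C7 olefin | C/C1=C/CC[C@]2(C)OC(=O)[C@H](C)[C@@H]3CC[C@@](C)(O)[C@@H]4[C@H]3[C@@H]2O[C@H]4C1 | intermediate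
30 | C11 acetate of 29 | C/C1=C/CC[C@]2(C)OC(=O)[C@H](C)[C@@H]3CC[C@@](C)(OC(C)=O)[C@@H]4[C@H]3[C@@H]2O[C@H]4C1 | intermediate
31 | (6S,7R)-6,7-dihydroxy lactone acetate (6,7-cis-diol, 6-epimer of 33) | O[C@H]1CC[C@]2(C)OC(=O)[C@H](C)[C@@H]3CC[C@@](C)(OC(C)=O)[C@@H]4[C@H]3[C@@H]2O[C@H]4C[C@@]1(C)O | intermediate
32 | (7R)-7-hydroxy-6-oxo lactone acetate | O=C1CC[C@]2(C)OC(=O)[C@H](C)[C@@H]3CC[C@@](C)(OC(C)=O)[C@@H]4[C@H]3[C@@H]2O[C@H]4C[C@@]1(C)O | intermediate
33 | (6R,7R)-6,7-dihydroxy lactone acetate (6-O-demethyl target) | O[C@@H]1CC[C@]2(C)OC(=O)[C@H](C)[C@@H]3CC[C@@](C)(OC(C)=O)[C@@H]4[C@H]3[C@@H]2O[C@H]4C[C@@]1(C)O | intermediate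
34 | CNP0238771.1, (1S,2S,3S,6R,7R,9S,10R,11R,14R,15R)-11-acetoxy-7-hydroxy-6-methoxy lactone | CO[C@@H]1CC[C@]2(C)OC(=O)[C@H](C)[C@@H]3CC[C@@](C)(OC(C)=O)[C@@H]4[C@H]3[C@@H]2O[C@H]4C[C@@]1(C)O | target

**Step count and risks**

Total steps: 26. Longest linear sequence: 26 steps (fully linear from 1).

Steps most likely to fail:

1. Step 21 (oxidative lactonisation). The hydroxy aldehyde may fail to close onto the hindered tertiary C3 hydroxyl, so that oxidation stalls at the aldehyde, C15 epimerises through its enol, or the aldehyde is over-oxidised. The fallback sets out from triol 26. It is oxidised fully to the hydroxy acid F1 (TEMPO, PhI(OAc)2, MeCN/H2O). F1 is activated with 2-methyl-6-nitrobenzoic anhydride, Et3N and DMAP as the mixed anhydride F2, which should close under high dilution in toluene (Shiina lactonisation). The route is rejoined at lactone 29.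

2. Step 19 (methyl addition). Enolisation of the β-alkoxy ketone with opening of the tetrahydrofuran, or competing attack along the equatorial trajectory, would cost material or give the C11 epimer. The fallback sets out from ketone 23. Dimethylsulfonium methylide (Me3S+ I−, n-BuLi, THF, −10 °C; Corey–Chaykovsky reaction) is a less basic carbon nucleophile that adds irreversibly in the axial sense. It should give the spiro-epoxide F3 with the oxygen equatorial. LiEt3BH then opens F3 at its methylene carbon, and the route is rejoined at diol 24.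

3. Step 25 (C6 reduction). Hydride delivery to the wrong face, if the ring adopts a conformation in which the C7 oxygen cannot direct, would return cis-diol 31. The fallback sets out from ketone 32 and installs the methoxy group and the C6 hydrogen together by ionic hydrogenation of the methyl oxocarbenium ion (MeOSiMe3, Et3SiH, Me3SiOTf cat., CH2Cl2, −78 °C). The silane should attack the cation from the open peripheral face. The product is expected as the 7-O-trimethylsilyl ether F4 of the target, and HF·pyridine should free 34 directly, so steps 25 and 26 are both bypassed.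

**Further compounds**

F1 | step 21 | hydroxy acid, C16 carboxylic acid corresponding to triol 26 | OC(=O)[C@H](C)[C@@H]1CC[C@@](C)(O)[C@@H]2[C@H]1[C@@H]3O[C@H]2C/C(C)=C\CC[C@]3(C)O
F2 | step 21 | mixed anhydride of F1 with 2-methyl-6-nitrobenzoic acid | Cc1cccc([N+](=O)[O-])c1C(=O)OC(=O)[C@H](C)[C@@H]1CC[C@@](C)(O)[C@@H]2[C@H]1[C@@H]3O[C@H]2C/C(C)=C\CC[C@]3(C)O
F3 | step 19 | C11 spiro-epoxide of 23 (oxirane CH2 cis to H10, oxygen cis to C9) | CC(=C)[C@@H]1CC[C@@](C4)(O4)[C@@H]2[C@H]1[C@@H]3O[C@H]2C/C(C)=C\CC[C@]3(C)O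
F4 | step 25 | 7-O-trimethylsilyl ether of 34 | CO[C@@H]1CC[C@]2(C)OC(=O)[C@H](C)[C@@H]3CC[C@@](C)(OC(C)=O)[C@@H]4[C@H]3[C@@H]2O[C@H]4C[C@@]1(C)O[Si](C)(C)C
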